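**Retrosynthetic overview**

1. Atom labels follow the target tetrahydrofuran: O1, C2 (guaiacyl), C3 (carrying the C9H2O arm), C4 (carrying the C7'H2-aryl arm), C5. The strategy rests on this ring: with C5 raised to a carbonyl it is a γ-aryl butyrolactone whose β-carbon C3 lacks only C9 and whose α-carbon C4 lacks only C7'.
2. Agastinol 19 ⇐ (debenzylation) ester 18 ⇐ (esterification) alcohol 16 + acid 17; the C9 hydroxyl is unmasked from a C9–SiMe2Ph group (16 ⇐ 15).
3. Tetrahydrofuran 15 ⇐ (O1–C5 etherification, C2 untouched) diol 13 ⇐ (LiAlH4) lactone 12 ⇐ (face-selective hydrogenation, sets C4) arylidene lactone 11.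
4. Key disconnection: 11 ⇐ butenolide 5 + silylmethyl Grignard reagent 7 (C3–C9, sets C3 trans to C2) + O-benzylvanillin 1 (C4=C7') in one conjugate addition/aldol condensation. Butenolide 5 ⇐ asymmetric alkynylation of 1 with methyl propiolate 2, semi-hydrogenation and lactonisation (sets C2).
5. Ring order: the lactone ring is formed first (step 2), opened by reduction (step 6) and reclosed as the tetrahydrofuran (step 7). Silicon carries phenyl, not alkoxy, because an alkoxysilane would not survive LiAlH4 and the diol alkoxides of steps 6 and 7.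

Key step: step 4

Assumption: the ProPhenol enantiomer that delivers the alkynylzinc to the Re face of aldehyde 1 is taken to be (R,R); the sense is checked on the first batch (MTPA esters) and the antipodal ligand is used if the opposite alcohol forms.

**Route**

Step 1
Reactants: 1 O-benzylvanillin (4-benzyloxy-3-methoxybenzaldehyde); 2 methyl propiolate
Product: 3 methyl (4S)-4-[4-(benzyloxy)-3-methoxyphenyl]-4-hydroxybut-2-ynoate
Conditions: 2 (3 equiv), Me2Zn (3 equiv), (R,R)-ProPhenol (10 mol %), Ph3PO (20 mol %), toluene, 4 °C; aq NH4Cl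
Reagents that add atoms: none
Why: Catalytic enantioselective alkynylation of an aryl aldehyde by a zinc alkynylide formed in situ, under dinuclear zinc–ProPhenol control; Re-face delivery sets the carbinol centre as S.

Step 2
Reactants: 3 methyl (4S)-4-[4-(benzyloxy)-3-methoxyphenyl]-4-hydroxybut-2-ynoate
Product: 5 (5R)-5-[4-(benzyloxy)-3-methoxyphenyl]furan-2(5H)-one, via Z-hydroxy enoate 4 (not isolated)
Conditions: H2 (1 atm), Pd/CaCO3 poisoned with Pb(OAc)2, quinoline, EtOAc, rt; then PPTS (cat.), CH2Cl2, rt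
Reagents that add atoms: none
Why: Syn semi-hydrogenation of the alkyne gives the Z-enoate, whose hydroxyl then lactonises onto the ester (intramolecular transesterification) under mild acid, which avoids base-induced racemisation through the 2-hydroxyfuran tautomer; the carbinol centre is untouched and its descriptor changes from S to R only through the CIP priorities.

Step 3
Reactants: 6 (chloromethyl)dimethylphenylsilane
Product: 7 [(dimethylphenylsilyl)methyl]magnesium chloride
Conditions: Mg turnings, BrCH2CH2Br (cat.), THF, rt to 40 °C; titrated before use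
Reagents that add atoms: magnesium, [Mg]
Why: Grignard formation by insertion of magnesium into the C–Cl bond of an α-silyl chloride; the reagent has no β-hydrogen and should be stable in THF.

Step 4
Reactants: 5 (5R)-5-[4-(benzyloxy)-3-methoxyphenyl]furan-2(5H)-one; 7 [(dimethylphenylsilyl)methyl]magnesium chloride; 1 O-benzylvanillin
Product: 11 (3E,4R,5R)-3-[4-(benzyloxy)-3-methoxybenzylidene]-5-[4-(benzyloxy)-3-methoxyphenyl]-4-[(dimethylphenylsilyl)methyl]dihydrofuran-2(3H)-one, via magnesium enolate 8 (not isolated), via aldol adduct 9 (not isolated), via mesylate 10 (not isolated)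
Conditions: 7 (2.2 equiv), CuBr·SMe2 (1.1 equiv), THF, −78 °C; 5, −78 to −40 °C; 1 (1.5 equiv), −78 °C; aq NH4Cl; crude aldol: MsCl, Et3N, CH2Cl2, 0 °C; then DBU, 0 °C to rt
Reagents that add atoms: none
Why: Grignard reagent 7 and CuBr·SMe2 form a magnesium bis(silylmethyl)cuprate that adds to the β-carbon of 5 by π-complexation, oxidative addition and reductive elimination, the closest known reaction type being the copper-mediated conjugate addition of silylmethyl Grignard reagents to enones and γ-substituted butenolides. No ring is closed; the C3–C9 bond and the C4=C7' double bond are made on the existing lactone ring. The new C3 stereocentre is controlled by the C2 aryl group, which blocks its own face of the planar butenolide so that the silylmethyl group enters trans to it. Magnesium enolate 8 then adds to aldehyde 1 (aldol addition), and mesylation of adduct 9 followed by DBU-induced E1cB elimination of 10 should give the conjugated E-arylidene, so the mixed configuration of 9 at C4 and C7' is of no consequence. The step needs 1,4- over 1,2-addition and must not remove the acidic γ-hydrogen of 5, which would racemise C2; the soft, weakly basic cuprate at −78 °C should secure both, and the silylmethyl group has no β-hydrogen and serves as a robust hydroxymethyl anion equivalent.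

Step 5
Reactants: 11 (3E,4R,5R)-3-[4-(benzyloxy)-3-methoxybenzylidene]-5-[4-(benzyloxy)-3-methoxyphenyl]-4-[(dimethylphenylsilyl)methyl]dihydrofuran-2(3H)-one
Product: 12 (3S,4R,5R)-3-[4-(benzyloxy)-3-methoxybenzyl]-5-[4-(benzyloxy)-3-methoxyphenyl]-4-[(dimethylphenylsilyl)methyl]dihydrofuran-2(3H)-one
Conditions: H2 (1 atm), 10% Pd/C, 2,2'-bipyridyl (0.5 equiv), EtOAc, rt
Reagents that add atoms: none
Why: Heterogeneous catalytic hydrogenation (syn addition) should deliver hydrogen to C4 from the face opposite the adjacent C3 silylmethyl group, placing the benzyl arm cis to it, while the nitrogen-base poison suppresses hydrogenolysis of the aryl benzyl ethers and of the benzylic lactone C–O bond.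

Step 6
Reactants: 12 (3S,4R,5R)-3-[4-(benzyloxy)-3-methoxybenzyl]-5-[4-(benzyloxy)-3-methoxyphenyl]-4-[(dimethylphenylsilyl)methyl]dihydrofuran-2(3H)-one
Product: 13 (1R,2R,3S)-3-[4-(benzyloxy)-3-methoxybenzyl]-1-[4-(benzyloxy)-3-methoxyphenyl]-2-[(dimethylphenylsilyl)methyl]butane-1,4-diol
Conditions: LiAlH4, THF, 0 °C; H2O, aq NaOH work-up
Reagents that add atoms: none
Why: Hydride reduction of the lactone to the 1,4-diol; no stereocentre is touched, and the Si–C bonds and benzyl ethers are inert to LiAlH4.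

Step 7
Reactants: 13 (1R,2R,3S)-3-[4-(benzyloxy)-3-methoxybenzyl]-1-[4-(benzyloxy)-3-methoxyphenyl]-2-[(dimethylphenylsilyl)methyl]butane-1,4-diol
Product: 15 (2R,3R,4S)-4-[4-(benzyloxy)-3-methoxybenzyl]-2-[4-(benzyloxy)-3-methoxyphenyl]-3-[(dimethylphenylsilyl)methyl]tetrahydrofuran, via primary tosylate 14 (not isolated)
Conditions: TsCl (1.05 equiv), Et3N, DMAP (cat.), CH2Cl2, 0 °C; solvent exchange; NaH, THF, 0 °C to rt
Reagents that add atoms: none
Why: Selective sulfonylation of the primary hydroxyl over the hindered secondary benzylic one, then intramolecular Williamson etherification (5-exo-tet) by the C2 alkoxide on C5; the C2–O bond is never broken, so C2 keeps its configuration.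

Step 8
Reactants: 15 (2R,3R,4S)-4-[4-(benzyloxy)-3-methoxybenzyl]-2-[4-(benzyloxy)-3-methoxyphenyl]-3-[(dimethylphenylsilyl)methyl]tetrahydrofuran
Product: 16 {(2R,3S,4S)-4-[4-(benzyloxy)-3-methoxybenzyl]-2-[4-(benzyloxy)-3-methoxyphenyl]tetrahydrofuran-3-yl}methanol
Conditions: t-BuOOH, KH, TBAF, DMF, rt to 70 °C; aq work-up
Reagents that add atoms: tert-butyl hydroperoxide, CC(C)(C)OO
Why: Fleming–Tamao oxidation in its nucleophilic variant (peroxide anion and fluoride attack silicon, the phenyl group is lost and the alkyl group migrates from silicon to oxygen), chosen because it avoids the acids and electrophiles that would ionise the benzylic ether at C2 or attack the electron-rich arenes; C9 is not stereogenic and the change of the C3 descriptor is formal.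

Step 9
Reactants: 16 {(2R,3S,4S)-4-[4-(benzyloxy)-3-methoxybenzyl]-2-[4-(benzyloxy)-3-methoxyphenyl]tetrahydrofuran-3-yl}methanol; 17 4-(benzyloxy)benzoic acid
Product: 18 {(2R,3S,4S)-4-[4-(benzyloxy)-3-methoxybenzyl]-2-[4-(benzyloxy)-3-methoxyphenyl]tetrahydrofuran-3-yl}methyl 4-(benzyloxy)benzoate
Conditions: EDC·HCl, DMAP, CH2Cl2, rt
Reagents that add atoms: none
Why: Steglich esterification (carbodiimide activation, DMAP acyl transfer) of an unhindered primary alcohol.

Step 10
Reactants: 18 {(2R,3S,4S)-4-[4-(benzyloxy)-3-methoxybenzyl]-2-[4-(benzyloxy)-3-methoxyphenyl]tetrahydrofuran-3-yl}methyl 4-(benzyloxy)benzoate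
Product: 19 agastinol, {(2R,3S,4S)-4-(4-hydroxy-3-methoxybenzyl)-2-(4-hydroxy-3-methoxyphenyl)tetrahydrofuran-3-yl}methyl 4-hydroxybenzoate
Conditions: H2 (1 atm), 10% Pd/C, EtOAc/EtOH, rt, stopped when debenzylation is complete
Reagents that add atoms: none
Why: Hydrogenolysis of the three aryl benzyl ethers under neutral conditions at atmospheric pressure; the benzylic C2–O bond of the tetrahydrofuran and the non-benzylic benzoate should be cleaved much more slowly or not at all, and no stereocentre is affected.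

**Compound list**

1 | O-benzylvanillin (4-benzyloxy-3-methoxybenzaldehyde) | COc1cc(C=O)ccc1OCc1ccccc1 | starting material
2 | methyl propiolate | C#CC(=O)OC | starting material
3 | methyl (4S)-4-[4-(benzyloxy)-3-methoxyphenyl]-4-hydroxybut-2-ynoate | COC(=O)C#C[C@H](c1ccc(OCc2ccccc2)c(OC)c1)O | intermediate
4 | methyl (2Z,4R)-4-[4-(benzyloxy)-3-methoxyphenyl]-4-hydroxybut-2-enoate | COC(=O)/C=C\[C@H](c1ccc(OCc2ccccc2)c(OC)c1)O | intermediate
5 | (5R)-5-[4-(benzyloxy)-3-methoxyphenyl]furan-2(5H)-one | O=C1C=C[C@H](c2ccc(OCc3ccccc3)c(OC)c2)O1 | intermediate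
6 | (chloromethyl)dimethylphenylsilane | ClC[Si](C)(C)c1ccccc1 | starting material
7 | [(dimethylphenylsilyl)methyl]magnesium chloride | Cl[Mg]C[Si](C)(C)c1ccccc1 | intermediate
8 | chloromagnesium enolate of the 4,5-trans lactone (silylmethyl on C4, aryl on C5) | Cl[Mg]OC1=C[C@@H](C[Si](C)(C)c2ccccc2)[C@H](c2ccc(OCc3ccccc3)c(OC)c2)O1 | intermediate
9 | (4R,5R)-3-{[4-(benzyloxy)-3-methoxyphenyl](hydroxy)methyl}-5-[4-(benzyloxy)-3-methoxyphenyl]-4-[(dimethylphenylsilyl)methyl]dihydrofuran-2(3H)-one, 3,4-trans, epimers at the carbinol carbon | O=C1O[C@@H](c2ccc(OCc3ccccc3)c(OC)c2)[C@H](C[Si](C)(C)c2ccccc2)[C@H]1C(O)c1ccc(OCc2ccccc2)c(OC)c1 | intermediate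
10 | methanesulfonate of 9 | O=C1O[C@@H](c2ccc(OCc3ccccc3)c(OC)c2)[C@H](C[Si](C)(C)c2ccccc2)[C@H]1C(OS(C)(=O)=O)c1ccc(OCc2ccccc2)c(OC)c1 | intermediate
11 | (3E,4R,5R)-3-[4-(benzyloxy)-3-methoxybenzylidene]-5-[4-(benzyloxy)-3-methoxyphenyl]-4-[(dimethylphenylsilyl)methyl]dihydrofuran-2(3H)-one | O=C1O[C@@H](c2ccc(OCc3ccccc3)c(OC)c2)[C@H](C[Si](C)(C)c2ccccc2)/C1=C\c1ccc(OCc2ccccc2)c(OC)c1 | intermediate
12 | (3S,4R,5R)-3-[4-(benzyloxy)-3-methoxybenzyl]-5-[4-(benzyloxy)-3-methoxyphenyl]-4-[(dimethylphenylsilyl)methyl]dihydrofuran-2(3H)-one | O=C1O[C@@H](c2ccc(OCc3ccccc3)c(OC)c2)[C@H](C[Si](C)(C)c2ccccc2)[C@@H]1Cc1ccc(OCc2ccccc2)c(OC)c1 | intermediate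
13 | (1R,2R,3S)-3-[4-(benzyloxy)-3-methoxybenzyl]-1-[4-(benzyloxy)-3-methoxyphenyl]-2-[(dimethylphenylsilyl)methyl]butane-1,4-diol | OC[C@@H](Cc1ccc(OCc2ccccc2)c(OC)c1)[C@@H](C[Si](C)(C)c1ccccc1)[C@@H](O)c1ccc(OCc2ccccc2)c(OC)c1 | intermediate
14 | primary (C4–O) p-toluenesulfonate of diol 13 | Cc1ccc(cc1)S(=O)(=O)OC[C@@H](Cc1ccc(OCc2ccccc2)c(OC)c1)[C@@H](C[Si](C)(C)c1ccccc1)[C@@H](O)c1ccc(OCc2ccccc2)c(OC)c1 | intermediate
15 | (2R,3R,4S)-4-[4-(benzyloxy)-3-methoxybenzyl]-2-[4-(benzyloxy)-3-methoxyphenyl]-3-[(dimethylphenylsilyl)methyl]tetrahydrofuran | C1O[C@@H](c2ccc(OCc3ccccc3)c(OC)c2)[C@H](C[Si](C)(C)c2ccccc2)[C@@H]1Cc1ccc(OCc2ccccc2)c(OC)c1 | intermediate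
16 | {(2R,3S,4S)-4-[4-(benzyloxy)-3-methoxybenzyl]-2-[4-(benzyloxy)-3-methoxyphenyl]tetrahydrofuran-3-yl}methanol | C1O[C@@H](c2ccc(OCc3ccccc3)c(OC)c2)[C@H](CO)[C@@H]1Cc1ccc(OCc2ccccc2)c(OC)c1 | intermediate
17 | 4-(benzyloxy)benzoic acid | O=C(O)c1ccc(OCc2ccccc2)cc1 | starting material
18 | {(2R,3S,4S)-4-[4-(benzyloxy)-3-methoxybenzyl]-2-[4-(benzyloxy)-3-methoxyphenyl]tetrahydrofuran-3-yl}methyl 4-(benzyloxy)benzoate | C1O[C@@H](c2ccc(OCc3ccccc3)c(OC)c2)[C@H](COC(=O)c2ccc(OCc3ccccc3)cc2)[C@@H]1Cc1ccc(OCc2ccccc2)c(OC)c1 | intermediate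
19 | agastinol | COc1cc(C[C@@H]2CO[C@@H](c3ccc(O)c(OC)c3)[C@@H]2COC(=O)c2ccc(O)cc2)ccc1O | target

**Step count**

Total: 10 steps. Longest linear sequence: 9 steps (steps 1, 2, 4, 5, 6, 7, 8, 9, 10 from O-benzylvanillin); step 3 is a one-step side branch.

**Steps most likely to fail**

Step 4. The silylmethyl ligand may transfer slowly from copper without a silyl chloride activator. That would leave time for γ-deprotonation of 5 (racemisation of C2) or give an enolate that is captured poorly by the aldehyde. DBU may also abstract the C3 hydrogen of 11 (vinylogous α-position) and erode C3. Fallback: the two bond formations are separated, setting out from 5. The conjugate addition is run with Grignard reagent 7, catalytic CuBr·SMe2 and TMSCl in THF at −78 °C, so that the enolate is silylated as it forms, giving the trimethylsilyl ketene acetal F1. Mild acidic work-up hydrolyses it to the saturated trans lactone (4R,5R)-5-[4-(benzyloxy)-3-methoxyphenyl]-4-[(dimethylphenylsilyl)methyl]dihydrofuran-2(3H)-one F2. F2 is deprotonated with LiN(SiMe3)2 (THF, −78 °C) to its lithium enolate F3, which adds to aldehyde 1. This returns to the route at aldol adduct 9, which is mesylated and eliminated as in step 4 to give 11.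

Step 5. Facial selectivity may be poor, because the C2 aryl group sits on the ring face opposite the C3 silylmethyl group and may compete as a shielding element; benzyl ethers may also be lost in part. Fallback: C4 is set by protonation instead of hydrogen delivery from a surface, setting out from 11. Conjugate reduction with NaBH4 and NiCl2·6H2O (MeOH/THF, 0 °C) spares the benzyl ethers and gives 12 together with, or mainly, the all-trans C3 epimer (3R,4R,5R)-lactone F4. The mixture is converted with LiN(SiMe3)2 (THF, −78 °C) into the lithium enolate F5 and quenched at −78 °C with 2,6-di-tert-butyl-4-methylphenol. The small proton donor should enter anti to the adjacent silylmethyl group (kinetic protonation), converging on the cis lactone and returning to the route at 12.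

Step 8. Cleavage of the phenyl–silicon bond under basic peroxide may be incomplete, or the substrate may degrade slowly at 70 °C. Fallback: a two-stage electrophilic sequence, setting out from 15. Ipso-protodesilylation with BF3·2AcOH (CH2Cl2, 0 °C to rt) removes the phenyl group as benzene and gives the fluorodimethylsilane F6. F6 is then oxidised under standard Tamao conditions (KF, KHCO3, H2O2, THF/MeOH, rt), returning to the route at 16. Any acid-induced reversible opening at the benzylic C2–O bond should reclose toward the thermodynamically preferred 2,3-trans arrangement, which is the one required.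

**Further compounds**

F1 | step 4 | {[(4R,5R)-5-[4-(benzyloxy)-3-methoxyphenyl]-4-[(dimethylphenylsilyl)methyl]-4,5-dihydrofuran-2-yl]oxy}trimethylsilane | C[Si](C)(C)OC1=C[C@@H](C[Si](C)(C)c2ccccc2)[C@H](c2ccc(OCc3ccccc3)c(OC)c2)O1
F2 | step 4 | (4R,5R)-5-[4-(benzyloxy)-3-methoxyphenyl]-4-[(dimethylphenylsilyl)methyl]dihydrofuran-2(3H)-one | O=C1C[C@@H](C[Si](C)(C)c2ccccc2)[C@H](c2ccc(OCc3ccccc3)c(OC)c2)O1
F3 | step 4 | lithium enolate of F2 | [Li]OC1=C[C@@H](C[Si](C)(C)c2ccccc2)[C@H](c2ccc(OCc3ccccc3)c(OC)c2)O1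
F4 | step 5 | (3R,4R,5R)-3-[4-(benzyloxy)-3-methoxybenzyl]-5-[4-(benzyloxy)-3-methoxyphenyl]-4-[(dimethylphenylsilyl)methyl]dihydrofuran-2(3H)-one | O=C1O[C@@H](c2ccc(OCc3ccccc3)c(OC)c2)[C@H](C[Si](C)(C)c2ccccc2)[C@H]1Cc1ccc(OCc2ccccc2)c(OC)c1
F5 | step 5 | lithium enolate of 12 and F4 | [Li]OC1=C(Cc2ccc(OCc3ccccc3)c(OC)c2)[C@@H](C[Si](C)(C)c2ccccc2)[C@H](c2ccc(OCc3ccccc3)c(OC)c2)O1
F6 | step 8 | fluoro({(2R,3R,4S)-4-[4-(benzyloxy)-3-methoxybenzyl]-2-[4-(benzyloxy)-3-methoxyphenyl]tetrahydrofuran-3-yl}methyl)dimethylsilane | C1O[C@@H](c2ccc(OCc3ccccc3)c(OC)c2)[C@H](C[Si](C)(C)F)[C@@H]1Cc1ccc(OCc2ccccc2)c(OC)c1
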